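## The problem

Target 16, (2R,3R)-2-(2,5-dihydroxy-4-methoxyphenyl)-3,5,6,7-tetramethoxychroman-4-one, is a flavanone in which ring A is the benzo ring, ring B the C2 aryl group and ring C the pyranone. Ring C carries two adjacent stereocentres in the trans arrangement, the benzylic ether carbon C2 and the methoxy-bearing C3 next to the C4 ketone. Ring A has the 5,6,7-trimethoxy pattern that results when 3,4,5-trimethoxyphenol 8 is acylated ortho to its hydroxyl, so O1 and the C4–C4a bond map onto one symmetrical, purchasable phenol. Ring B is a free methoxyhydroquinone that oxidises in air, fastest under base, which rules out basic end-game steps, late O-methylation and any excess oxidant in contact with the product. Both stereocentres are labile, but in different ways: enolisation at C3 followed by loss of O1 from C2 gives an achiral α-methoxychalcone and destroys both, whereas heterolysis of O1–C2, assisted by the ortho 2′-hydroxyl and the para 4′-methoxy group, gives an ortho-quinone methide and touches C2 only. C3 must therefore be set early and independently, and C2 can then be left to C3 under reversible closure, which favours ring B and the C3 methoxy group both equatorial. The enabling feature is that the 2′-hydroxyl is ortho to C2 and para to the 5′-hydroxyl: shifting two hydrogens turns 16 into a 2-methoxy-5-alkyl-para-quinone whose alkyl carbon is a C2 methylene and whose ring A phenol is free. That quinone is one Teuber oxidation away from a ring B phenol that lacks the C2′ oxygen, which is the ring of isovanillin 1.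

## Retrosynthesis

O1–C2 and C2′–O (16 back to 13). The first cut removes the ether bond O1–C2 of ring C together with the C2′–O bond of ring B. Read forwards, phenol 13 is oxidised para to its ring B hydroxyl to para-quinone 14, 14 tautomerises to ortho-quinone methide 15, and the ring A phenol of 15 closes ring C to give 16. Cutting O1–C2 alone in the conjugate-addition sense would make C3 trigonal in the precursor and give up the one secure stereocentre. Cutting it in the substitution sense would need a leaving group at an easily ionised benzylic carbon and a protected hydroquinone. The chosen cut keeps C3 tetrahedral, removes one ring, one stereocentre and one oxygen, and leaves a ring B identical to that of 1. The forward reaction must oxidise the ring B phenol and not the ketone-chelated ring A phenol, must keep the product hydroquinone 16 away from oxidant (a metered stoichiometric oxidant and a change of phase before the tautomerisation, not a catalytic aerobic system), and must move the C2 proton and not the C3 proton.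

Two O–benzyl bonds (13 back to 12). Both phenols of 13 are masked as benzyl ethers in ketone 12. Benzyl is preferred to acetal or silyl groups because both ethers fall in one neutral hydrogenolysis, which the C3 centre next to the ketone tolerates, and because benzyl ethers survive the organolithium and homogeneous hydrogenation steps that come earlier.

C4–C4a (12 back to 11 and 7). The aryl–acyl bond is cut to aryllithium 11, made from bromide 10, and N-methoxy-N-methylamide 7. Direct acylation of phenol 8 with acid 6 would be shorter and regiochemically safe, but it would expose the C3 centre, the benzyl ether and the methoxy group peri to the new carbonyl to a strong Lewis acid. The organometallic route gives two fragments of similar size, each with at most one stereocentre. It asks that 11 add to 7 faster than it removes the α-proton and that the tetrahedral adduct hold until the quench.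

Amide C–N and the C3 stereocentre (7 back to 6 and 5). Amide 7 comes from acid 6, and 6 from the (Z)-α-methoxycinnamic acid 5 by addition of hydrogen across the future C2–C3 bond. A catalytic asymmetric hydrogenation is preferred to an auxiliary-based alkylation, which needs a stoichiometric chiral reagent and more steps, and to α-oxygenation of a ketone enolate, which would need a separate O-methylation. Acid 5 is achiral, and its free carboxyl group is the directing group the catalyst needs.

C2=C3 of the acrylic acid (5 back to 2 and 3). The double bond is cut by a condensation between aldehyde 2 and methyl methoxyacetate 3, through ester 4. The C3 methoxy group arrives with 3, so no secondary alcohol is ever methylated. The thermodynamically preferred Z geometry of 5 (aryl trans to carboxyl) is the one the hydrogenation needs as a single isomer.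

Protecting group and halogen (2 back to 1; 10 back to 9 and 8). Aldehyde 2 is the benzyl ether of isovanillin 1. Bromide 10 comes from phenol 8 by O-benzylation to 9 and bromination. Since 8 is symmetrical, the two open positions of 9 are identical and each lies between the benzyloxy group and a methoxy group, so only the required substitution pattern can form.

## Roads not taken

Alternative 1: The C3–O and C2–C3 bonds are cut together. In the forward step the ring A diazoketone 2-diazo-1-[2-(methoxymethoxy)-4,5,6-trimethoxyphenyl]ethan-1-one A2 would be decomposed by Rh2(OAc)4 in the presence of methanol A3 and 2,5-bis(benzyloxy)-4-methoxybenzaldehyde A4 under a chiral acid. The oxonium ylide formed from the carbene and A3 would add to A4 and give the open-chain hydroxy ketone A1, (2R,3R)-3-[2,5-bis(benzyloxy)-4-methoxyphenyl]-3-hydroxy-2-methoxy-1-[2-(methoxymethoxy)-4,5,6-trimethoxyphenyl]propan-1-one; no ring closes. The step is convergent and builds two bonds and both stereocentres catalytically. Ring B arrives at its final oxidation level, so no oxidant is needed near the end, and in that respect this road is better than the chosen one. Its weak points are several. A2 has to be made from a hindered ring A acid by a diazoketone synthesis. A4 is an electron-rich, ortho-substituted and therefore sluggish electrophile, so a simple proton shift of the ylide (formal O–H insertion of A3) competes. Ring C still has to be closed after the acetal is removed. The carbinol carbon of A1 already has the spatial arrangement of C2 in 16, so an invertive closure would give the cis isomer, while an ionising closure would erase the centre the chiral acid had set and would rely on C3 alone, as the chosen plan does. Three benzyl ethers and one acetal must then be removed. Against a ring B that never meets an oxidant, the chosen plan sets a dependable way to fix C3, a single type of protecting group, and a final step that forms the ring, C2 and the last oxygen with nothing after it.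

Alternative 2: The C3–C4 and O1–C2 bonds are cut. In the forward step 2-(hydroxymethyl)-3,4,5-trimethoxyphenol A6 would be ionised at its benzylic carbon to an ortho-quinone methide. That carbon would be attacked by the enamine formed from methoxyacetaldehyde A7 and a chiral secondary amine, and the phenol would close onto the iminium carbon to give lactol A5, (2S,3S)-3,5,6,7-tetramethoxychroman-2-ol. Ring C and C3 are made in one organocatalytic step from the small pieces A6 and A7 without protecting groups on ring A. For the catalytic setting of C3 this is about equal to the hydrogenation of the chosen plan. The weak point is what A5 lacks, namely ring B and the C4 carbonyl. Ring B would have to be added to C2 as an aryl nucleophile, which opens ring C, and the ring would then have to be closed again with control at C2. C4 would have to be oxidised from a methylene to a ketone beside a more electron-rich, more easily oxidised benzylic C2, and the ring B hydroquinone would need protection throughout. The key step thus comes early and leaves the hardest operations for later, whereas in the chosen plan C4 is a ketone and ring B is attached from the first C–C bond onward.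

Alternative 3: The C3–C4 bond is cut. In the forward step the dialdehyde 2-{1-[2,5-bis(benzyloxy)-4-methoxyphenyl]-2-oxoethoxy}-4,5,6-trimethoxybenzaldehyde A9 would undergo an intramolecular crossed benzoin reaction under a chiral triazolylidene carbene. The C2 centre of A9 epimerises readily, so a dynamic kinetic closure to the 3-hydroxyflavanone A8, (2R,3R)-2-[2,5-bis(benzyloxy)-4-methoxyphenyl]-3-hydroxy-5,6,7-trimethoxychroman-4-one, would be possible. The step closes ring C, delivers the C4 ketone directly and addresses both stereocentres, and ring B carries its full oxygenation from the start. On these points it matches or exceeds the chosen plan. Its weak points lie in the substrate and in what follows. A9 is an α-aryl-α-aryloxy acetaldehyde, prone to enolisation, loss of phenoxide and air oxidation. The carbene must form its acyl-anion equivalent at the hindered, electron-rich ring A aldehyde and not at the more reactive aliphatic one, or the regioisomeric ketol results. A8 has a C3 hydroxyl, so an α-ketol must be O-methylated in a flavanone that opens under base, and two benzyl ethers must then be removed. The chosen plan brings the C3 methoxy group in with methyl methoxyacetate 3, uses only stable intermediates and ends at its key step; the price is a late oxidation that must be kept away from its own product.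

Key step: step 9

## Route

Remark: the sense of induction in step 3 (R ligand gives the 2R acid) is assigned by analogy with carboxylate-directed ruthenium–bisphosphine reductions of (Z)-α-alkoxyacrylic acids; should the opposite sense be found, the S ligand is used with no other change.

Remark: the exocyclic alkene geometry of quinone methide 15 is left undefined, since it is lost on ring closure.

Step 1
Reactants: 1 isovanillin (3-hydroxy-4-methoxybenzaldehyde)
Product: 2 3-(benzyloxy)-4-methoxybenzaldehyde
Conditions: BnBr, K2CO3, DMF, rt
Reagents that add atoms: benzyl bromide, BrCc1ccccc1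
Why: Williamson ether synthesis on the only acidic site; the aldehyde has no α-hydrogen and is inert to carbonate.

Step 2
Reactants: 2 3-(benzyloxy)-4-methoxybenzaldehyde; 3 methyl methoxyacetate
Product: 5 (Z)-3-[3-(benzyloxy)-4-methoxyphenyl]-2-methoxyprop-2-enoic acid, via methyl ester 4 (not isolated)
Conditions: NaOMe (3 equiv), 3 (3 equiv), MeOH, reflux; then 2 M aq NaOH, reflux; HCl to pH 2
Reagents that add atoms: sodium hydroxide, [Na+].[OH-]
Why: Claisen-type aldol condensation of the ester enolate with a non-enolisable aldehyde, followed by E1cB dehydration, should give the more stable Z acrylate (aryl trans to the carboxyl group); saponification in the same flask gives the acid, which can be crystallised as a single isomer.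

Step 3
Reactants: 5 (Z)-3-[3-(benzyloxy)-4-methoxyphenyl]-2-methoxyprop-2-enoic acid
Product: 6 (R)-3-[3-(benzyloxy)-4-methoxyphenyl]-2-methoxypropanoic acid
Conditions: H2 (30 bar), Ru(OAc)2[(R)-BINAP] (1 mol%), MeOH, 40 °C
Reagents that add atoms: none
Why: Carboxylate-directed asymmetric hydrogenation of an α-alkoxyacrylic acid by a divalent ruthenium bisphosphine complex, a reaction type known for α-alkoxycinnamic acids; the chiral ligand selects the alkene face of the chelated substrate and so sets the future C3, while the benzyl ether is untouched by this homogeneous catalyst.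

Step 4
Reactants: 6 (R)-3-[3-(benzyloxy)-4-methoxyphenyl]-2-methoxypropanoic acid
Product: 7 (R)-3-[3-(benzyloxy)-4-methoxyphenyl]-N,2-dimethoxy-N-methylpropanamide
Conditions: CDI, CH2Cl2, rt; then MeNHOMe·HCl, rt
Reagents that add atoms: N,O-dimethylhydroxylamine hydrochloride, CNOC.Cl
Why: Amidation through the acyl imidazole; no strong base is present and an α-alkoxy acid cannot form an azlactone, so the stereocentre should be retained.

Step 5
Reactants: 8 3,4,5-trimethoxyphenol
Product: 9 5-(benzyloxy)-1,2,3-trimethoxybenzene
Conditions: BnBr, K2CO3, DMF, rt
Reagents that add atoms: benzyl bromide, BrCc1ccccc1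
Why: Williamson ether synthesis of an unhindered phenol.

Step 6
Reactants: 9 5-(benzyloxy)-1,2,3-trimethoxybenzene
Product: 10 1-(benzyloxy)-2-bromo-3,4,5-trimethoxybenzene
Conditions: NBS (1.0 equiv), MeCN, 0 °C
Reagents that add atoms: N-bromosuccinimide, O=C1CCC(=O)N1Br
Why: Electrophilic aromatic bromination of a tetra-alkoxybenzene; the two open positions are equivalent by symmetry, so only one monobromide can form, and one equivalent at low temperature limits dibromination.

Step 7
Reactants: 10 1-(benzyloxy)-2-bromo-3,4,5-trimethoxybenzene; 7 (R)-3-[3-(benzyloxy)-4-methoxyphenyl]-N,2-dimethoxy-N-methylpropanamide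
Product: 12 (R)-1-[2-(benzyloxy)-4,5,6-trimethoxyphenyl]-3-[3-(benzyloxy)-4-methoxyphenyl]-2-methoxypropan-1-one, via aryllithium 11 (not isolated)
Conditions: 10 (1.3 equiv), n-BuLi (1.25 equiv), THF, −78 °C; then 7, −78 to −40 °C; aq NH4Cl
Reagents that add atoms: none
Why: Bromine–lithium exchange followed by Weinreb ketone synthesis; the chelated tetrahedral adduct collapses only on quench, so no ketone is exposed to the organolithium and the α-methoxy centre should survive.

Step 8
Reactants: 12 (R)-1-[2-(benzyloxy)-4,5,6-trimethoxyphenyl]-3-[3-(benzyloxy)-4-methoxyphenyl]-2-methoxypropan-1-one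
Product: 13 (R)-1-(2-hydroxy-4,5,6-trimethoxyphenyl)-3-(3-hydroxy-4-methoxyphenyl)-2-methoxypropan-1-one
Conditions: H2 (1 atm), Pd/C, EtOAc, rt
Reagents that add atoms: none
Why: Hydrogenolysis of two aryl benzyl ethers under neutral conditions; the electron-rich aryl ketone with two ortho substituents is slow to reduce and the C3 centre is not exposed to acid or base.

Step 9
Reactants: 13 (R)-1-(2-hydroxy-4,5,6-trimethoxyphenyl)-3-(3-hydroxy-4-methoxyphenyl)-2-methoxypropan-1-one
Product: 16 (2R,3R)-2-(2,5-dihydroxy-4-methoxyphenyl)-3,5,6,7-tetramethoxychroman-4-one, via para-quinone 14 (not isolated), via ortho-quinone methide 15 (not isolated)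
Conditions: (KSO3)2NO (2.05 equiv), KH2PO4, H2O/acetone, 0 °C; extraction into degassed CH2Cl2; i-Pr2NEt (0.2 equiv), CH2Cl2 (0.01 M), Ar, −20 °C to rt; AcOH
Reagents that add atoms: potassium nitrosodisulfonate, [K+].[K+].[O-]S(=O)(=O)N([O])S(=O)(=O)[O-]
Why: Proposed new method: the nitroxyl radical abstracts the O–H hydrogen of the ring B phenol, a second equivalent couples at the free para carbon (the future C2′), and loss of HN(SO3K)2 gives para-quinone 14, which is extracted into degassed CH2Cl2 away from the oxidant. There the amine moves a proton from the quinone-bound CH2 (the future C2) to the distal C5′ oxygen and gives ortho-quinone methide 15, and the ring A phenol adds to its exocyclic carbon, forming O1–C2 and restoring the aromatic hydroquinone. The closest known reaction types are the Teuber oxidation of para-unsubstituted phenols to para-quinones and the tautomerisation of alkyl-para-quinones to quinone methides that are captured intramolecularly by oxygen nucleophiles; joining the two on a 2′-hydroxydihydrochalcone is the new element. Ring C closes by a 6-exo-trig oxa-conjugate addition. C2 is set by C3: in the chair-like closure ring B and the C3 methoxy group are both equatorial, and because the 2′-hydroxyl lets O1–C2 reopen through 15 without touching C3, the trans (2R,3R) isomer is also where equilibration ends. Selectivity for ring B should come from the ring A hydroxyl being hydrogen-bonded to the ketone and deactivated by the acyl group, which makes its hydrogen hard to abstract. Two equivalents of oxidant and the phase switch keep 16 from the oxidant, and hydrogen exchange between 14 and 16 corrects itself because the overall oxidation level is fixed and only the open-chain quinone can cyclise. A hindered tertiary amine in catalytic amount, low temperature and high dilution are chosen so that the phenol adds before the C3 proton of 15 is lost and before 15 can dimerise.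

## Compound list

1 | isovanillin (3-hydroxy-4-methoxybenzaldehyde) | COc1ccc(C=O)cc1O | starting material
2 | 3-(benzyloxy)-4-methoxybenzaldehyde | COc1ccc(C=O)cc1OCc1ccccc1 | intermediate
3 | methyl methoxyacetate | COCC(=O)OC | starting material
4 | methyl (Z)-3-[3-(benzyloxy)-4-methoxyphenyl]-2-methoxyprop-2-enoate | COc1ccc(/C=C(\OC)C(=O)OC)cc1OCc1ccccc1 | intermediate
5 | (Z)-3-[3-(benzyloxy)-4-methoxyphenyl]-2-methoxyprop-2-enoic acid | COc1ccc(/C=C(\OC)C(=O)O)cc1OCc1ccccc1 | intermediate
6 | (R)-3-[3-(benzyloxy)-4-methoxyphenyl]-2-methoxypropanoic acid | COc1ccc(C[C@@H](OC)C(=O)O)cc1OCc1ccccc1 | intermediate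
7 | (R)-3-[3-(benzyloxy)-4-methoxyphenyl]-N,2-dimethoxy-N-methylpropanamide | COc1ccc(C[C@@H](OC)C(=O)N(C)OC)cc1OCc1ccccc1 | intermediate
8 | 3,4,5-trimethoxyphenol | COc1cc(O)cc(OC)c1OC | starting material
9 | 5-(benzyloxy)-1,2,3-trimethoxybenzene | COc1cc(OCc2ccccc2)cc(OC)c1OC | intermediate
10 | 1-(benzyloxy)-2-bromo-3,4,5-trimethoxybenzene | COc1cc(OCc2ccccc2)c(Br)c(OC)c1OC | intermediate
11 | [2-(benzyloxy)-4,5,6-trimethoxyphenyl]lithium | [Li]c1c(OCc2ccccc2)cc(OC)c(OC)c1OC | intermediate
12 | (R)-1-[2-(benzyloxy)-4,5,6-trimethoxyphenyl]-3-[3-(benzyloxy)-4-methoxyphenyl]-2-methoxypropan-1-one | COc1ccc(C[C@@H](OC)C(=O)c2c(OCc3ccccc3)cc(OC)c(OC)c2OC)cc1OCc1ccccc1 | intermediate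
13 | (R)-1-(2-hydroxy-4,5,6-trimethoxyphenyl)-3-(3-hydroxy-4-methoxyphenyl)-2-methoxypropan-1-one | COc1ccc(C[C@@H](OC)C(=O)c2c(O)cc(OC)c(OC)c2OC)cc1O | intermediate
14 | 2-[(2R)-3-(2-hydroxy-4,5,6-trimethoxyphenyl)-2-methoxy-3-oxopropyl]-5-methoxycyclohexa-2,5-diene-1,4-dione | COC1=CC(=O)C(C[C@@H](OC)C(=O)c2c(O)cc(OC)c(OC)c2OC)=CC1=O | intermediate
15 | 4-hydroxy-6-[(2R)-3-(2-hydroxy-4,5,6-trimethoxyphenyl)-2-methoxy-3-oxopropylidene]-3-methoxycyclohexa-2,4-dien-1-one | COC1=CC(=O)C(=C[C@@H](OC)C(=O)c2c(O)cc(OC)c(OC)c2OC)C=C1O | intermediate
16 | (2R,3R)-2-(2,5-dihydroxy-4-methoxyphenyl)-3,5,6,7-tetramethoxychroman-4-one | COc1cc(O)c([C@H]2Oc3cc(OC)c(OC)c(OC)c3C(=O)[C@@H]2OC)cc1O | target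

## Step count and least certain steps

Total step count: 9. Longest linear sequence: 7 steps (steps 1, 2, 3, 4, 7, 8, 9); steps 5 and 6 form the second branch.

Step 9 (key step, proposed new method). Three processes are most likely to go wrong. The first is attack on the wrong ring or over-oxidation: hydrogen abstraction from the ring A phenol, which carries a para methoxy group, or further oxidation of freshly formed hydroquinone if tautomerisation starts while oxidant is still present. For the same reason a catalytic aerobic system such as O2 with Co(salen) (divalent cobalt) is not used, since it would stay in contact with the product. The second is loss of the C3 proton from 15 toward the α-methoxychalcone, which would close to racemic material. The third is intermolecular reaction of 15 at higher concentration.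

The fallback gives up the oxidative entry and reaches 15 by a known non-oxidative route, acid-induced loss of a silanol from an ortho-hydroxybenzylic silyl ether. It sets out from bromide 10, used as aryllithium 11, and comes back to the route at 15, which closes to 16 in the same flask. Commercial 2-methoxyhydroquinone is dibenzylated with BnBr and K2CO3 to 1,4-bis(benzyloxy)-2-methoxybenzene F1 , and Vilsmeier–Haack formylation of F1 with POCl3 and DMF, para to the methoxy group, gives 2,5-bis(benzyloxy)-4-methoxybenzaldehyde F2 . Separately, (R)-4-benzyloxazolidin-2-one is N-acylated with n-BuLi and methoxyacetyl chloride to (4R)-4-benzyl-3-(2-methoxyacetyl)oxazolidin-2-one F3 . The dibutylboron enolate of F3 , made with Bu2BOTf and Et3N in CH2Cl2 at −78 °C, adds to F2 in an Evans syn aldol reaction and gives (4R)-4-benzyl-3-[(2R,3S)-3-[2,5-bis(benzyloxy)-4-methoxyphenyl]-3-hydroxy-2-methoxypropanoyl]oxazolidin-2-one F4 . In F4 the auxiliary has set the methoxy-bearing carbon in the configuration of C3 of 16. Transamination of F4 with AlMe3 and MeNHOMe·HCl gives (2R,3S)-3-[2,5-bis(benzyloxy)-4-methoxyphenyl]-3-hydroxy-N,2-dimethoxy-N-methylpropanamide F5 . Silylation of F5 with TBSOTf and 2,6-lutidine gives (2R,3S)-3-[2,5-bis(benzyloxy)-4-methoxyphenyl]-3-[(tert-butyldimethylsilyl)oxy]-N,2-dimethoxy-N-methylpropanamide F6 . Aryllithium 11 is added to F6 at −78 °C and gives (2R,3S)-1-[2-(benzyloxy)-4,5,6-trimethoxyphenyl]-3-[2,5-bis(benzyloxy)-4-methoxyphenyl]-3-[(tert-butyldimethylsilyl)oxy]-2-methoxypropan-1-one F7 . Hydrogenolysis of the three benzyl ethers of F7 over Pd/C gives (2R,3S)-3-[(tert-butyldimethylsilyl)oxy]-3-(2,5-dihydroxy-4-methoxyphenyl)-1-(2-hydroxy-4,5,6-trimethoxyphenyl)-2-methoxypropan-1-one F8 . Finally F8 is treated with a catalytic sulfonic acid in degassed CH2Cl2, which expels tert-butyldimethylsilanol from the ortho-hydroxybenzylic carbon and gives 15. The carbinol configuration is irrelevant because it is erased in 15, and no oxidant is involved at any stage.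

Step 3. The most likely failures are insufficient face selectivity with this electron-rich substrate, an induction sense opposite to the one assumed, or contamination by the E acid, which is reduced to the other enantiomer. The fallback replaces catalytic hydrogenation by an auxiliary-controlled alkylation. It sets out from 2 and comes back to the route at 6. Aldehyde 2 is reduced with NaBH4 in MeOH to [3-(benzyloxy)-4-methoxyphenyl]methanol F9 , and F9 is converted with PBr3 in CH2Cl2 into 2-(benzyloxy)-4-(bromomethyl)-1-methoxybenzene F10 . (S)-4-Benzyloxazolidin-2-one is N-acylated with methoxyacetyl chloride to (4S)-4-benzyl-3-(2-methoxyacetyl)oxazolidin-2-one F11 . Then F11 is deprotonated with NaHMDS in THF at −78 °C and alkylated with F10 on the face away from the benzyl group, which gives (4S)-4-benzyl-3-[(2R)-3-[3-(benzyloxy)-4-methoxyphenyl]-2-methoxypropanoyl]oxazolidin-2-one F12 . LiOH and H2O2 remove the auxiliary from F12 and give 6.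

Step 7. The most likely failures are removal of the α-proton of 7 by the hindered aryllithium (recovered, partly racemised amide), and rearrangement or butylation of 11 if the exchange mixture warms. The fallback moves the C–C bond formation to the aldehyde oxidation level, where addition is much faster than deprotonation. It sets out from 7 and comes back to the route at 12. Amide 7 is reduced with DIBAL-H in THF at −78 °C to (R)-3-[3-(benzyloxy)-4-methoxyphenyl]-2-methoxypropanal F13 , which is used at once because it epimerises easily. Aryllithium 11 adds to F13 at −78 °C and gives (2R)-1-[2-(benzyloxy)-4,5,6-trimethoxyphenyl]-3-[3-(benzyloxy)-4-methoxyphenyl]-2-methoxypropan-1-ol F14 as a mixture of carbinol epimers. Buffered Dess–Martin oxidation of F14 converts both epimers into 12.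

## Further compounds

F1 | step 9 | 1,4-bis(benzyloxy)-2-methoxybenzene | COc1cc(OCc2ccccc2)ccc1OCc1ccccc1
F2 | step 9 | 2,5-bis(benzyloxy)-4-methoxybenzaldehyde | COc1cc(OCc2ccccc2)c(C=O)cc1OCc1ccccc1
F3 | step 9 | (4R)-4-benzyl-3-(2-methoxyacetyl)oxazolidin-2-one | COCC(=O)N1C(=O)OC[C@H]1Cc1ccccc1
F4 | step 9 | (4R)-4-benzyl-3-[(2R,3S)-3-[2,5-bis(benzyloxy)-4-methoxyphenyl]-3-hydroxy-2-methoxypropanoyl]oxazolidin-2-one | COc1cc(OCc2ccccc2)c([C@H](O)[C@@H](OC)C(=O)N2C(=O)OC[C@H]2Cc2ccccc2)cc1OCc1ccccc1
F5 | step 9 | (2R,3S)-3-[2,5-bis(benzyloxy)-4-methoxyphenyl]-3-hydroxy-N,2-dimethoxy-N-methylpropanamide | COc1cc(OCc2ccccc2)c([C@H](O)[C@@H](OC)C(=O)N(C)OC)cc1OCc1ccccc1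
F6 | step 9 | (2R,3S)-3-[2,5-bis(benzyloxy)-4-methoxyphenyl]-3-[(tert-butyldimethylsilyl)oxy]-N,2-dimethoxy-N-methylpropanamide | COc1cc(OCc2ccccc2)c([C@H](O[Si](C)(C)C(C)(C)C)[C@@H](OC)C(=O)N(C)OC)cc1OCc1ccccc1
F7 | step 9 | (2R,3S)-1-[2-(benzyloxy)-4,5,6-trimethoxyphenyl]-3-[2,5-bis(benzyloxy)-4-methoxyphenyl]-3-[(tert-butyldimethylsilyl)oxy]-2-methoxypropan-1-one | COc1cc(OCc2ccccc2)c([C@H](O[Si](C)(C)C(C)(C)C)[C@@H](OC)C(=O)c2c(OCc3ccccc3)cc(OC)c(OC)c2OC)cc1OCc1ccccc1
F8 | step 9 | (2R,3S)-3-[(tert-butyldimethylsilyl)oxy]-3-(2,5-dihydroxy-4-methoxyphenyl)-1-(2-hydroxy-4,5,6-trimethoxyphenyl)-2-methoxypropan-1-one | COc1cc(O)c([C@H](O[Si](C)(C)C(C)(C)C)[C@@H](OC)C(=O)c2c(O)cc(OC)c(OC)c2OC)cc1O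
F9 | step 3 | [3-(benzyloxy)-4-methoxyphenyl]methanol | COc1ccc(CO)cc1OCc1ccccc1
F10 | step 3 | 2-(benzyloxy)-4-(bromomethyl)-1-methoxybenzene | COc1ccc(CBr)cc1OCc1ccccc1
F11 | step 3 | (4S)-4-benzyl-3-(2-methoxyacetyl)oxazolidin-2-one | COCC(=O)N1C(=O)OC[C@@H]1Cc1ccccc1
F12 | step 3 | (4S)-4-benzyl-3-[(2R)-3-[3-(benzyloxy)-4-methoxyphenyl]-2-methoxypropanoyl]oxazolidin-2-one | COc1ccc(C[C@@H](OC)C(=O)N2C(=O)OC[C@@H]2Cc2ccccc2)cc1OCc1ccccc1
F13 | step 7 | (R)-3-[3-(benzyloxy)-4-methoxyphenyl]-2-methoxypropanal | COc1ccc(C[C@@H](OC)C=O)cc1OCc1ccccc1
F14 | step 7 | (2R)-1-[2-(benzyloxy)-4,5,6-trimethoxyphenyl]-3-[3-(benzyloxy)-4-methoxyphenyl]-2-methoxypropan-1-ol | COc1ccc(C[C@@H](OC)C(O)c2c(OCc3ccccc3)cc(OC)c(OC)c2OC)cc1OCc1ccccc1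
A1 | alternative 1 | (2R,3R)-3-[2,5-bis(benzyloxy)-4-methoxyphenyl]-3-hydroxy-2-methoxy-1-[2-(methoxymethoxy)-4,5,6-trimethoxyphenyl]propan-1-one | COCOc1cc(OC)c(OC)c(OC)c1C(=O)[C@H](OC)[C@H](O)c1cc(OCc2ccccc2)c(OC)cc1OCc1ccccc1
A2 | alternative 1 | 2-diazo-1-[2-(methoxymethoxy)-4,5,6-trimethoxyphenyl]ethan-1-one | COCOc1cc(OC)c(OC)c(OC)c1C(=O)C=[N+]=[N-]
A3 | alternative 1 | methanol | CO
A4 | alternative 1 | 2,5-bis(benzyloxy)-4-methoxybenzaldehyde | COc1cc(OCc2ccccc2)c(C=O)cc1OCc1ccccc1
A5 | alternative 2 | (2S,3S)-3,5,6,7-tetramethoxychroman-2-ol | O[C@H]1Oc2cc(OC)c(OC)c(OC)c2C[C@@H]1OC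
A6 | alternative 2 | 2-(hydroxymethyl)-3,4,5-trimethoxyphenol | COc1cc(O)c(CO)c(OC)c1OC
A7 | alternative 2 | methoxyacetaldehyde | COCC=O
A8 | alternative 3 | (2R,3R)-2-[2,5-bis(benzyloxy)-4-methoxyphenyl]-3-hydroxy-5,6,7-trimethoxychroman-4-one | COc1cc(OCc2ccccc2)c([C@H]3Oc4cc(OC)c(OC)c(OC)c4C(=O)[C@@H]3O)cc1OCc1ccccc1
A9 | alternative 3 | 2-{1-[2,5-bis(benzyloxy)-4-methoxyphenyl]-2-oxoethoxy}-4,5,6-trimethoxybenzaldehyde | COc1cc(OCc2ccccc2)c(C(C=O)Oc2cc(OC)c(OC)c(OC)c2C=O)cc1OCc1ccccc1
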